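**Retrosynthetic overview** (ring A = catechol ring, ring B = cyclohexanone ring, rings C/D = naphthalene)
1. The strategy rests on C4 of ring B: a diarylmethine carbon that is benzylic to naphthalene C1 (whose C4 oxygen is para, so a cation at C4 of ring B is stabilised) and bonded to C4a of ring A, which is para to the C7 oxygen (a nucleophilic arene carbon).
2. Last disconnection: the four O–benzyl bonds and C2–CO2H; the target comes from enol β-keto benzyl ester 13 by hydrogenolysis and decarboxylation.
3. Key disconnection: C4–C4a of ring B; 13 comes from racemic donor–acceptor cyclopropane 12 by chiral Lewis acid ring opening and Friedel–Crafts closure, which sets C4.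
4. Cyclopropane 12 comes from β-keto ester 4 (from 2,3-dihydroxybenzoic acid) and naphthaldehyde 9 (from 1,5-dimethoxynaphthalene) by Knoevenagel condensation and Corey–Chaykovsky methylene transfer.
5. Ring order: rings A, C and D are bought; the cyclopropane is made in step 7 and traded for ring B in step 8.

Key step: step 8

Assumption: the sense of induction of the scandium–PyBOX catalyst cannot be predicted with confidence; the route is written with the ligand defined as the enantiomer that gives (S)-C4.

Step 1
Reactants: 1 2,3-dihydroxybenzoic acid
Product: 2 benzyl 2,3-bis(benzyloxy)benzoate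
Conditions: BnBr (3.5 equiv), K2CO3 (4 equiv), DMF, 60 °C
Reagents that add atoms: benzyl bromide, BrCc1ccccc1
Why: Williamson alkylation of both phenoxides and of the carboxylate under carbonate base is a standard exhaustive benzylation that should deliver the two ethers and the ester in one operation.

Step 2
Reactants: 2 benzyl 2,3-bis(benzyloxy)benzoate; 3 benzyl acetate
Product: 4 benzyl 3-[2,3-bis(benzyloxy)phenyl]-3-oxopropanoate
Conditions: 3 (1.5 equiv), LiN(SiMe3)2 (3 equiv), THF, −78 °C; then 2, −78 → 0 °C; then 1 M HCl
Reagents that add atoms: none
Why: Crossed Claisen condensation in which the lithium enolate of benzyl acetate acylates the non-enolisable aryl ester, the leaving alkoxide being the same benzyloxide as in the enolate partner so that no ester scrambling is possible, and deprotonation of the product by excess base drives the reaction.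

Step 3
Reactants: 5 1,5-dimethoxynaphthalene
Product: 7 4,8-dimethoxynaphthalene-1-carbaldehyde, via aryl iminium chloride 6 (not isolated)
Conditions: POCl3 (1.5 equiv), DMF, 0 → 90 °C; then ice-water, warm
Reagents that add atoms: N,N-dimethylformamide, CN(C)C=O; water, O
Why: Vilsmeier–Haack formylation of the symmetrical diether should occur para to one methoxy group (the position peri to the other), and the iminium group then deactivates the ring system against a second substitution.

Step 4
Reactants: 7 4,8-dimethoxynaphthalene-1-carbaldehyde
Product: 8 4-hydroxy-8-methoxynaphthalene-1-carbaldehyde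
Conditions: NaSEt (2 equiv), DMF, 100 °C; then 1 M HCl
Reagents that add atoms: none
Why: Nucleophilic (SN2) demethylation by thiolate should be fastest at the 4-methoxy group because its aryloxide leaving group is conjugated with the para formyl group (a vinylogous carboxylate), whereas the 8-methoxy oxygen on the other ring has no conjugation with C1, and the naphtholate formed resists a second cleavage.

Step 5
Reactants: 8 4-hydroxy-8-methoxynaphthalene-1-carbaldehyde
Product: 9 4-(benzyloxy)-8-methoxynaphthalene-1-carbaldehyde
Conditions: BnBr (1.2 equiv), K2CO3 (1.5 equiv), DMF, rt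
Reagents that add atoms: benzyl bromide, BrCc1ccccc1
Why: Williamson etherification of the acidic naphthol proceeds under mild carbonate conditions that leave the aldehyde untouched.

Step 6
Reactants: 4 benzyl 3-[2,3-bis(benzyloxy)phenyl]-3-oxopropanoate; 9 4-(benzyloxy)-8-methoxynaphthalene-1-carbaldehyde
Product: 10 benzyl 2-[2,3-bis(benzyloxy)benzoyl]-3-[4-(benzyloxy)-8-methoxynaphthalen-1-yl]prop-2-enoate (E/Z mixture)
Conditions: piperidine (0.2 equiv), AcOH (0.2 equiv), toluene, reflux, Dean–Stark trap
Reagents that add atoms: none
Why: Knoevenagel condensation of the active methylene with the aldehyde through its piperidinium iminium ion, driven by azeotropic removal of water; the alkene geometry is of no consequence because the next step is stepwise.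

Step 7
Reactants: 10 benzyl 2-[2,3-bis(benzyloxy)benzoyl]-3-[4-(benzyloxy)-8-methoxynaphthalen-1-yl]prop-2-enoate; 11 trimethylsulfoxonium iodide
Product: 12 racemic benzyl 1-[2,3-bis(benzyloxy)benzoyl]-2-[4-(benzyloxy)-8-methoxynaphthalen-1-yl]cyclopropane-1-carboxylate (both diastereomers)
Conditions: 11 (1.3 equiv), NaH (1.2 equiv), DMSO, rt; then 10 in THF, 0 °C → rt; chromatography on Et3N-deactivated silica
Reagents that add atoms: none
Why: Corey–Chaykovsky cyclopropanation in which the sulfoxonium ylide adds in conjugate fashion to the doubly activated alkene and the resulting 1,3-dicarbonyl enolate closes the ring by 3-exo-tet displacement of dimethyl sulfoxide; the two stereocentres form without control and are erased in step 8.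

Step 8
Reactants: 12 racemic benzyl 1-[2,3-bis(benzyloxy)benzoyl]-2-[4-(benzyloxy)-8-methoxynaphthalen-1-yl]cyclopropane-1-carboxylate
Product: 13 benzyl (4S)-7,8-bis(benzyloxy)-4-[4-(benzyloxy)-8-methoxynaphthalen-1-yl]-1-hydroxy-3,4-dihydronaphthalene-2-carboxylate (enol tautomer of the β-keto ester)
Conditions: Sc(OTf)3 (10 mol %), 2,6-bis(4-phenyl-4,5-dihydrooxazol-2-yl)pyridine (12 mol %) as the single enantiomer that gives (4S)-13, 4 Å MS, CH2Cl2 (0.01 M), −20 °C → rt
Reagents that add atoms: none
Why: Proposed new method: the scandium–PyBOX complex should chelate the two carbonyl oxygens of the β-keto ester, the cyclopropane bond between the quaternary carbon (future C2) and the naphthyl-bearing carbon (future C4) should heterolyse to a scandium 1,3-dicarbonyl enolate tethered through C3 to a benzylic cation stabilised by the para benzyloxy group of the naphthalene, and the aroyl ring, now attached to an enolate carbon instead of a free ketone, should attack this cation through its only free ortho carbon (future C4a), after which rearomatisation and proton transfer give the enol ester. The closest known reaction types are the Lewis acid-promoted formal homo-Nazarov cyclisation of aryl 2-arylcyclopropyl ketones to 4-aryl-1-tetralones, which is racemic, and the dynamic kinetic asymmetric Friedel–Crafts opening of racemic donor–acceptor cyclopropanes by chiral Lewis acids, which is intermolecular; the intramolecular enantioconvergent form has not been shown. Ring B is closed by intramolecular Friedel–Crafts alkylation that forms C4–C4a, a six-membered closure that is endo with respect to the arene C4a–C8a bond. C4, the only new stereocentre, is planar in the ring-opened species, so both enantiomers and both diastereomers of 12 converge, and its configuration should be decided by the phenyl groups of the ligand, which sit above and below the chelate plane two atoms from C4 and should let the arene swing onto one face of the cation only, much as chelated chiral Lewis acids fix the sense of ring closure in Nazarov cyclisations of α-alkoxycarbonyl dienones. The step needs C-arylation at C4a to win over O-closure of the enolate (Cloke–Wilson-type), proton loss from C3 and intermolecular arylation: O-closure should be reversible because the benzylic C–O bond re-ionises easily, C4a is activated by the para C7 benzyloxy group, and high dilution disfavours bimolecular paths.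

Step 9
Reactants: 13 benzyl (4S)-7,8-bis(benzyloxy)-4-[4-(benzyloxy)-8-methoxynaphthalen-1-yl]-1-hydroxy-3,4-dihydronaphthalene-2-carboxylate
Product: 15 (4S)-7,8-dihydroxy-4-(4-hydroxy-8-methoxynaphthalen-1-yl)-3,4-dihydronaphthalen-1(2H)-one (the target), via beta-keto acid 14 (not isolated)
Conditions: H2 (1 atm), 10% Pd/C, EtOAc–MeOH, rt; filter under argon; then toluene–EtOAc, 60 °C
Reagents that add atoms: none
Why: Hydrogenolysis over palladium should cleave the three benzyl ethers and the benzyl ester while leaving the methyl ether and the diarylmethine C4–H intact, and the cyclic β-keto acid then decarboxylates thermally through the usual six-membered transition state, C4 being non-enolisable and so keeping its configuration.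

**Compound list**
1 | 2,3-dihydroxybenzoic acid | OC(=O)c1cccc(O)c1O | starting material
2 | benzyl 2,3-bis(benzyloxy)benzoate | O=C(OCc1ccccc1)c1cccc(OCc2ccccc2)c1OCc1ccccc1 | intermediate
3 | benzyl acetate | CC(=O)OCc1ccccc1 | starting material
4 | benzyl 3-[2,3-bis(benzyloxy)phenyl]-3-oxopropanoate | O=C(CC(=O)OCc1ccccc1)c1cccc(OCc2ccccc2)c1OCc1ccccc1 | intermediate
5 | 1,5-dimethoxynaphthalene | COc1cccc2c(OC)cccc12 | starting material
6 | [(4,8-dimethoxynaphthalen-1-yl)methylidene]dimethylammonium chloride (not isolated) | COc1cccc2c(OC)ccc(C=[N+](C)C)c12.[Cl-] | intermediate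
7 | 4,8-dimethoxynaphthalene-1-carbaldehyde | COc1cccc2c(OC)ccc(C=O)c12 | intermediate
8 | 4-hydroxy-8-methoxynaphthalene-1-carbaldehyde | COc1cccc2c(O)ccc(C=O)c12 | intermediate
9 | 4-(benzyloxy)-8-methoxynaphthalene-1-carbaldehyde | COc1cccc2c(OCc3ccccc3)ccc(C=O)c12 | intermediate
10 | benzyl 2-[2,3-bis(benzyloxy)benzoyl]-3-[4-(benzyloxy)-8-methoxynaphthalen-1-yl]prop-2-enoate (E/Z mixture) | COc1cccc2c(OCc3ccccc3)ccc(C=C(C(=O)OCc3ccccc3)C(=O)c3cccc(OCc4ccccc4)c3OCc3ccccc3)c12 | intermediate
11 | trimethylsulfoxonium iodide | C[S+](C)(C)=O.[I-] | starting material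
12 | racemic benzyl 1-[2,3-bis(benzyloxy)benzoyl]-2-[4-(benzyloxy)-8-methoxynaphthalen-1-yl]cyclopropane-1-carboxylate (both diastereomers) | COc1cccc2c(OCc3ccccc3)ccc(C3CC3(C(=O)OCc3ccccc3)C(=O)c3cccc(OCc4ccccc4)c3OCc3ccccc3)c12 | intermediate
13 | benzyl (4S)-7,8-bis(benzyloxy)-4-[4-(benzyloxy)-8-methoxynaphthalen-1-yl]-1-hydroxy-3,4-dihydronaphthalene-2-carboxylate | COc1cccc2c(OCc3ccccc3)ccc([C@@H]3CC(C(=O)OCc4ccccc4)=C(O)c4c3ccc(OCc5ccccc5)c4OCc5ccccc5)c12 | intermediate
14 | (4S)-7,8-dihydroxy-4-(4-hydroxy-8-methoxynaphthalen-1-yl)-1-oxo-1,2,3,4-tetrahydronaphthalene-2-carboxylic acid (C2 epimers, not isolated) | COc1cccc2c(O)ccc([C@@H]3CC(C(O)=O)C(=O)c4c3ccc(O)c4O)c12 | intermediate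
15 | (4S)-7,8-dihydroxy-4-(4-hydroxy-8-methoxynaphthalen-1-yl)-3,4-dihydronaphthalen-1(2H)-one | COc1cccc2c(O)ccc([C@@H]3CCC(=O)c4c3ccc(O)c4O)c12 | target

**Step count and risks**

Total steps: 9. Longest linear sequence: 7 (steps 3, 4, 5, 6, 7, 8, 9 from 1,5-dimethoxynaphthalene).

Steps most likely to fail:

1. Step 8. The arene may not discriminate well between the two faces of the planar C4 cation, giving low enantiomeric purity, or the ring-opened species may be drained into O-closure, proton loss from C3 or intermolecular arylation. The fallback sets out from 12 and uses known chemistry. In(OTf)3 (10 mol %) in 1,2-dichloroethane at 0 °C → rt, an achiral Lewis acid formal homo-Nazarov cyclisation, should give racemic benzyl 7,8-bis(benzyloxy)-4-[4-(benzyloxy)-8-methoxynaphthalen-1-yl]-1-hydroxy-3,4-dihydronaphthalene-2-carboxylate F1. Preparative chromatography of F1 on a chiral stationary phase (cellulose or amylose carbamate) separates the enantiomers and returns to the route at 13.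

2. Step 7. The enolate may close through oxygen instead of carbon in the ring-forming displacement, and the strongly polarised cyclopropane may open under the basic conditions or on silica. The fallback sets out from 4 and 9 and also bypasses the Knoevenagel step. Regitz diazo transfer to 4 (4-acetamidobenzenesulfonyl azide, Et3N, MeCN) gives benzyl 3-[2,3-bis(benzyloxy)phenyl]-2-diazo-3-oxopropanoate F2. Wittig methylenation of 9 (Ph3P=CH2 from methyltriphenylphosphonium bromide and KOtBu, THF) gives 1-(benzyloxy)-4-ethenyl-5-methoxynaphthalene F3. Rh2(OAc)4-catalysed carbenoid cyclopropanation of F3 with F2 (CH2Cl2, slow addition of F2) returns to the route at 12.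

3. Step 4. Regioselectivity may be lost (cleavage of the 8-methyl ether or of both ethers), or the aldehyde may degrade under hot thiolate. The fallback sets out from 7 and replaces selective deprotection by selective protection. BBr3 (CH2Cl2, −78 °C → rt) cleaves both methyl ethers to 4,8-dihydroxynaphthalene-1-carbaldehyde F4. The 4-hydroxyl, a vinylogous acid through the para formyl group, is benzylated selectively (BnBr 1 equiv, NaHCO3, DMF) to 4-(benzyloxy)-8-hydroxynaphthalene-1-carbaldehyde F5. Methylation of the remaining peri hydroxyl, which reacts as its phenoxide (MeI, K2CO3, DMF), returns to the route at 9.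

Further compounds
F1 | step 8 | racemic benzyl 7,8-bis(benzyloxy)-4-[4-(benzyloxy)-8-methoxynaphthalen-1-yl]-1-hydroxy-3,4-dihydronaphthalene-2-carboxylate | COc1cccc2c(OCc3ccccc3)ccc(C3CC(C(=O)OCc4ccccc4)=C(O)c4c3ccc(OCc5ccccc5)c4OCc5ccccc5)c12
F2 | step 7 | benzyl 3-[2,3-bis(benzyloxy)phenyl]-2-diazo-3-oxopropanoate | [N-]=[N+]=C(C(=O)OCc1ccccc1)C(=O)c1cccc(OCc2ccccc2)c1OCc1ccccc1
F3 | step 7 | 1-(benzyloxy)-4-ethenyl-5-methoxynaphthalene | COc1cccc2c(OCc3ccccc3)ccc(C=C)c12
F4 | step 4 | 4,8-dihydroxynaphthalene-1-carbaldehyde | O=Cc1ccc(O)c2cccc(O)c12
F5 | step 4 | 4-(benzyloxy)-8-hydroxynaphthalene-1-carbaldehyde | O=Cc1ccc(OCc2ccccc2)c2cccc(O)c12
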